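# Proposed synthesis of CNP0196585.1 through a furan / oxyallyl-cation (4+3) cycloaddition

## Structural features

The target is a hydroazulene: a cyclopentane (C1–C5) fused through the C1–C5 bond to a cycloheptene (C5, C6, C7, C8, C9, C10, C1), with the C7 oxygen esterified by 3,4-dimethoxybenzoic acid. C1 (quaternary, methyl), C5 (tertiary carbinol) and C4 (isopropyl) are contiguous, and methyl, hydroxyl and isopropyl all sit on one face of the five-membered ring, so the ring fusion is cis. The C7 ester oxygen lies on the face of the seven-membered ring opposite to the C5 hydroxyl and is allylic to the trisubstituted C8=C9 olefin (methyl on C8). Fragile points are the tertiary C5 alcohol (dehydration; retro-aldol if a free C5 alkoxide ever faces a C7 ketone), the allylic ester (ionisation in acid) and the olefin, which forbids a late hydrogenation. The real difficulty is the pair of vicinal fully substituted carbons C1/C5, with the methyl cis to both the hydroxyl and the C4 isopropyl, inside a seven-membered ring. The key step uses the fact that C5–C6–C7–C8–C9, with oxygen on C5 and C7 and unsaturation at C9, is the bridgehead/three-carbon-bridge array of an 8-oxabicyclo[3.2.1]oct-6-en-3-one. C5 and C9 are then the α-carbons and C1 and C10 the β-carbons of a furan fused to the five-membered ring, and C6–C7–C8 is an oxyallyl unit.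

## Logic of the disconnections

**22 to 20 and 21.** The acyl C–O bond at C7 is cut. The ester is the most labile group and its acid part is an article of commerce. The forward step must acylate the secondary allylic hydroxyl beside the tertiary one; the steric difference allows this.

**20 to 18 (through 19).** The C8=C9 olefin and the C5 hydroxyl are reconnected as a C5–O–C9 ether with chlorine on C8. The flexible hydroxy cycloheptene becomes a rigid oxygen-bridged bicycle in which C7 and C1 can be set by facial bias, and the olefin is deferred to the last skeletal step, so hydrogenation is allowed before it. The forward step must break C9–O and nothing else: a carbanion at C8 has only one β-oxygen able to leave once the C7 hydroxyl is the alkoxide 19.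

**18 to 17.** The C1 methyl is traced back to a cyclopropane by re-forming the C10–CH2 bond. A methyl on a quaternary carbon next to the fully substituted C5 is the hardest group to attach by polar bond formation; as one edge of a three-membered ring it comes from an olefin. The forward step must cleave only the CH–CH2 bond and leave C–Cl and C–O bonds alone.

**17 to 16.** The C7 carbinol is returned to the ketone that the cycloaddition delivers. The forward step must bring hydride to the face away from the C1–C10 bridge.

**16 to 15.** The cyclopropane bonds C1–CH2 and C10–CH2 are cut, uncovering the C1=C10 olefin that the furan leaves behind. The forward step must transfer methylene to the face of the bridge oxygen.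

**15 to 11 and 13 (through 14).** The bonds C5–C6 and C8–C9 are cut. The seven-membered ring falls into a furan part (C9, C10, C1, C5 and the oxygen) and a three-carbon oxyallyl part (C6–C7–C8). One ring, two skeletal bonds and three stereocentres are removed at once, and 11 keeps a single stereocentre. The forward step needs the chlorine/methyl terminus at C9 and attack anti to isopropyl. The extra chlorine on C8 is deliberate: without it C6 and C8 would both be enolisable, the bridge could open in either direction, and the opened hydroxy dienone would be a tropone hydrate.

**13 to 12.** One C–Cl bond is cut; the forward step is a geminal α-chlorination.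

**11 to 9 (through 10).** The furan is taken back to a butenolide: C9 returns to the carboxyl level and C5 becomes an sp3 carbinol carbon. Reduction must stop at the lactol, and the dehydration must not touch C4.

**9 to 6 and 7 (through 8).** The C1=C10 double bond and the acyl C9–O bond are cut; both come from one two-carbon reagent. O-acylation must precede olefination, which the ketene secures by reacting with the hydroxyl first.

**6 to 4 (through 5).** The C5–O bond is cut; the oxygen is placed by oxidation of a regiodefined enol ether. This oxygen ends as the tertiary hydroxyl of the target.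

**4 to 1 and 2 (through 3).** The C4–isopropyl bond is cut. This is the only stereocentre made by reagent control; all others derive from it. The conjugate addition must be highly enantioselective and the enolate must be trapped before it equilibrates.

## Other disconnections considered

Alternative 1: The cut is the C1–C5 bond between the two fully substituted fusion carbons, with the five-membered ring still open between C3 and C4.
- **Forward step:** the eleven-membered lactone A1 (carbonyl C4, MOM ether on C5, allylic oxygen on C3, C7 silyloxy, C8=C9 in place) is converted to its silyl ketene acetal with LiN(SiMe3)2 and Me3SiCl. Ireland–Claisen rearrangement then contracts it to the cycloheptene acid A2, with carboxyl (C4) and vinyl (C2=C3) cis.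
- **In favour:** the most congested bond is made intramolecularly in a pericyclic step. Both quaternary centres arise together, with relative configuration set by olefin and ketene-acetal geometry in a ring-constrained transition state. The C7 oxygen and the C8=C9 olefin need no later adjustment. On the C1/C5 problem this is the equal of the chosen plan or better, since no separate methylation is needed.
- **Against:** A1 is a medium-ring lactone whose closure and enolate geometry both need control. The absolute configuration is relayed from C7 alone. After the rearrangement C4 must still gain isopropyl, a bond to C3 and a new stereocentre, which costs several steps.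
- **Comparison:** the mechanism is cleaner than a cationic cycloaddition with a regiochemical question, but the C4 centre comes last instead of first and the step count would be clearly higher.

Alternative 2: The cut is C1–C2.
- **Forward step:** the diazoketone A3 (seven-membered ring complete, C1 a tertiary methyl-bearing CH cis to the C5 side chain, C5 as silyl ether, C4 set) is decomposed with Rh2(OAc)4. The C2 carbenoid inserts into the C1–H bond and gives the cyclopentanone A4.
- **In favour:** insertion into an electron-rich tertiary C–H bond five atoms away is the preferred mode and goes with retention. The quaternary centre therefore comes from a tertiary one that is easy to set. As a way of making C1 this is at least the equal of cyclopropanation and hydrogenolysis, and one step shorter at that point.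
- **Against:** C4, C5 and C1 must already sit on the seven-membered ring, so the stereochemical problem is moved into the precursor. Insertion at C6–H, attack on the silyl ether oxygen and cyclopropanation of C8=C9 are conceivable side paths. Afterwards the C3 ketone must be removed and the C7 oxygen introduced by allylic oxidation next to C10 and the C8 methyl.
- **Comparison:** the chosen plan brings the C7 oxygen in with the three-carbon partner, needs no late C–H oxidation, and is shorter after its key step.

Alternative 3: The cuts are C6–C7 and C4–C5.
- **Forward step:** heating the 2-methylene-5-isopropenyltetrahydrofuran A5 causes a Claisen shift that expands the ring to the cyclohept-4-enone A6. Me2AlCl in the same vessel then promotes a carbonyl-ene reaction of the pendant trisubstituted olefin with the C5 ketone, giving the bicyclic alcohol A7 with isopropenyl cis to hydroxyl.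
- **In favour:** both rings and the C4/C5 centres come from one pot and from a precursor with a single controlling stereocentre (C1). The concerted ene transition state accounts for the cis isopropenyl/hydroxyl relation. For the carbon skeleton this is the most step-economic of the four plans and better than the chosen one.
- **Against:** the enol ether A5 is acid-sensitive and its quaternary C1 must be made enantioselectively. The fusion sense (hydroxyl cis to the C1 methyl) depends on the conformation of the seven-membered ketone in the ene step. A7 lacks the C7 oxygen, so an allylic oxidation (C7 against C10 and the C8 methyl, on the right face) and a selective hydrogenation of isopropenyl beside C8=C9 remain.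
- **Comparison:** the chosen plan is weaker on skeleton economy but stronger on the oxygenation pattern, because both oxygens and the olefin position come directly from the cycloaddition partners.

Key step: step 6

Remark: locants C1–C10 are those of the hydroazulene skeleton defined under Structural features and are used for every intermediate; 22 is read as the cis-fused isomer with C1 methyl, C5 hydroxyl and C4 isopropyl on one face.
Remark: the oxyallyl partner is 3,3-dichlorobutan-2-one, so C8 of the adduct carries chlorine beside methyl; the C8 configuration of 15–19 is not controlled (SMILES show chlorine on the bridge-oxygen face) and is erased in step 10.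
Assumption: 2 and 7 are catalogue reagents.

## Route

Step 1
Reactants: 1 cyclopent-2-en-1-one; 2 diisopropylzinc
Product: 4 trimethyl{[(3R)-3-(propan-2-yl)cyclopent-1-en-1-yl]oxy}silane, via zinc enolate 3 (not isolated)
Conditions: i-Pr2Zn, Cu(OTf)2 (cat.), chiral amino-acid-derived Schiff-base phosphine ligand (cat.), toluene, −30 °C; then Me3SiOTf, 0 °C
Reagents that add atoms: trimethylsilyl trifluoromethanesulfonate, C[Si](C)(C)OS(=O)(=O)C(F)(F)F
Why: Copper-catalysed asymmetric conjugate addition of a dialkylzinc to a cyclic enone; the chiral copper complex selects the enone face and sets C4 (the ligand antipode leading to the (S)-ketone framework is used), and silylation of the zinc enolate fixes the enol ether toward the carbon next to the new stereocentre.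

Step 2
Reactants: 4 trimethyl{[(3R)-3-(propan-2-yl)cyclopent-1-en-1-yl]oxy}silane
Product: 6 (2R,3R)-2-hydroxy-3-(propan-2-yl)cyclopentan-1-one, via silyloxy ketone 5 (not isolated)
Conditions: mCPBA, NaHCO3, CH2Cl2, −20 °C; then Et3N·3HF, THF, 0 °C
Reagents that add atoms: 3-chloroperoxybenzoic acid, OOC(=O)c1cccc(Cl)c1
Why: Rubottom oxidation: epoxidation of the enol ether anti to isopropyl, silyl migration and desilylation place oxygen on the carbon between carbonyl and stereocentre; this oxygen is the future C5 hydroxyl, and the new carbinol centre is transient.

Step 3
Reactants: 6 (2R,3R)-2-hydroxy-3-(propan-2-yl)cyclopentan-1-one; 7 (triphenylphosphoranylidene)ketene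
Product: 9 (6R,6aR)-6-(propan-2-yl)-4,5,6,6a-tetrahydro-2H-cyclopenta[b]furan-2-one, via ester ylide 8 (not isolated)
Conditions: toluene, 90 °C
Reagents that add atoms: none
Why: The hydroxyl adds to the ketene to give a stabilised acyl ylide that closes by intramolecular Wittig olefination on the neighbouring ketone (butenolide annulation of an α-hydroxy ketone); the isopropyl centre is β to the carbonyl and is not touched.

Step 4
Reactants: 9 (6R,6aR)-6-(propan-2-yl)-4,5,6,6a-tetrahydro-2H-cyclopenta[b]furan-2-one
Product: 11 (6R)-6-(propan-2-yl)-5,6-dihydro-4H-cyclopenta[b]furan, via lactol 10 (not isolated)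
Conditions: i-Bu2AlH, CH2Cl2, −78 °C; then 1 M H2SO4, 0 °C to rt
Reagents that add atoms: none
Why: Hydride reduction of the butenolide to the lactol and acid-promoted 1,4-dehydration give the aromatic furan, a standard butenolide-to-furan conversion; the isopropyl-bearing carbon is never α to a carbonyl, so its configuration should be safe.

Step 5
Reactants: 12 3-chlorobutan-2-one
Product: 13 3,3-dichlorobutan-2-one
Conditions: SO2Cl2 (1.1 equiv), neat, 40 °C
Reagents that add atoms: sulfuryl chloride, ClS(Cl)(=O)=O
Why: α-Chlorination of a ketone through its enol; the second chlorine should enter at the already chlorinated, more substituted α-carbon (geminal dichlorination), leaving the methyl group on the other side enolisable.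

Step 6
Reactants: 11 (6R)-6-(propan-2-yl)-5,6-dihydro-4H-cyclopenta[b]furan; 13 3,3-dichlorobutan-2-one
Product: 15 6-chloro-6-methyl-3-(propan-2-yl)-2,3,6,7-tetrahydro-1H-3a,7-epoxyazulen-5(4H)-one (bridge oxygen cis to isopropyl), via oxyallyl cation 14 (not isolated)
Conditions: NaOCH2CF3 (1.5 equiv), CF3CH2OH, 0 °C to rt, 13 (1.5 equiv) added slowly to 11 and base
Reagents that add atoms: none
Why: Alkoxide removes a proton from the methyl group of 13 and, in the ionising and weakly nucleophilic alcohol, the enolate loses chloride to give the 1-chloro-1-methyl-2-oxyallyl cation 14, a two-electron three-carbon component. It adds across the furan diene of 11 at the two α-carbons; the closest known reaction type is the (4+3) cycloaddition of oxyallyl cations from α-chloro ketones with furans under these conditions. The seven-membered carbocycle is closed by this intermolecular cycloaddition, both bonds (C8–C9 and C5–C6) forming on one furan face, in concert or by C8–C9 bonding followed by closure of the enolate carbon C6 onto the furanyl cation at C5, and the furan oxygen becomes the one-atom bridge. C5 is controlled by the C4 isopropyl group, which blocks its own face, so C6 bonds anti to it and the bridge oxygen ends on the isopropyl face. C9 is tied to C5 because the bridge can only be cis. C8 (chlorine/methyl) is not controlled and need not be, since it becomes trigonal in step 10. The regiochemistry needed is the chlorinated, fully substituted terminus to the unsubstituted furan carbon C9 and CH2 to the fusion carbon C5; sterics (the reverse sense would join two fully substituted carbons) and electronics (the cation-stabilised terminus pairs with the more nucleophilic C9) point the same way. The furan is the limiting component and the cation is generated slowly to limit its capture by alkoxide.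

Step 7
Reactants: 15 6-chloro-6-methyl-3-(propan-2-yl)-2,3,6,7-tetrahydro-1H-3a,7-epoxyazulen-5(4H)-one
Product: 16 exo-cyclopropane of 15 (CH2 across C1 and C10 on the bridge-oxygen face)
Conditions: Et2Zn, CH2I2, CH2Cl2, 0 °C to rt
Reagents that add atoms: diiodomethane, ICI
Why: Simmons–Smith cyclopropanation (Furukawa reagent) of the strained trisubstituted C1=C10 olefin; the zinc carbenoid can only reach the face carrying the bridge oxygen because the other face lies over the C6–C7–C8 bridge, so the new CH2, the future C1 methyl, should be cis to the C5 oxygen.

Step 8
Reactants: 16 exo-cyclopropane of 15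
Product: 17 C7 alcohol of 16 (hydroxyl toward the C1–C10 bridge)
Conditions: LiBH(s-Bu)3, THF, −78 °C; AcOH quench at −78 °C
Reagents that add atoms: none
Why: Hydride reduction of a bridged ketone; the C1–C10 bridge closes one face of C7, so the bulky borohydride should attack from the open face and leave the hydroxyl pointing toward that bridge, which is anti to the C5 oxygen as in the target; the cold acidic quench avoids epoxide closure of the chlorohydrin alkoxide.

Step 9
Reactants: 17 C7 alcohol of 16
Product: 18 6-chloro-6,8a-dimethyl-3-(propan-2-yl)octahydro-3a,7-epoxyazulen-5-ol (C1 methyl cis to the bridge oxygen)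
Conditions: H2 (4 atm), PtO2, AcOH, 25–40 °C
Reagents that add atoms: none
Why: Catalytic hydrogenolysis of a cyclopropane at its least substituted and least hindered bond (C10–CH2), the classical route to an angular methyl; C1 keeps the carbon on the face where it was delivered, and the tertiary chloride, the ether bridge and the alcohol should be inert to platinum in acetic acid.

Step 10
Reactants: 18 6-chloro-6,8a-dimethyl-3-(propan-2-yl)octahydro-3a,7-epoxyazulen-5-ol
Product: 20 (3R,3aS,5R,8aR)-6,8a-dimethyl-3-(propan-2-yl)-2,3,4,5,8,8a-hexahydroazulene-3a,5(1H)-diol, via lithium alkoxide 19 (not isolated)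
Conditions: n-BuLi (1.05 equiv), THF, −78 °C; then lithium 4,4′-di-tert-butylbiphenylide (2.5 equiv), −78 °C; NH4Cl (aq)
Reagents that add atoms: none
Why: After deprotonation of the C7 hydroxyl, reductive lithiation of the tertiary chloride gives a C8 carbanion that expels the β-ether oxygen on C9 (Boord-type reductive elimination of a β-halo ether), opening the bridge to the C8=C9 olefin and the C5 alkoxide. The C7 alkoxide cannot leave, so the direction of opening is fixed, and an equatorial C8–Li bond is antiperiplanar to the C9–O ring bond.

Step 11
Reactants: 20 (3R,3aS,5R,8aR)-6,8a-dimethyl-3-(propan-2-yl)-2,3,4,5,8,8a-hexahydroazulene-3a,5(1H)-diol; 21 3,4-dimethoxybenzoyl chloride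
Product: 22 (3R,3aS,5R,8aR)-3a-hydroxy-6,8a-dimethyl-3-(propan-2-yl)-1,2,3,3a,4,5,8,8a-octahydroazulen-5-yl 3,4-dimethoxybenzoate
Conditions: Et3N, DMAP (cat.), CH2Cl2, 0 °C to rt
Reagents that add atoms: none
Why: Acylation of the secondary allylic alcohol with an acid chloride under nucleophilic catalysis; the tertiary C5 hydroxyl is too hindered to react under these conditions.

## Compound list

1 | cyclopent-2-en-1-one | O=C1C=CCC1 | starting material
2 | diisopropylzinc | CC(C)[Zn]C(C)C | starting material
3 | isopropylzinc enolate, isopropyl{[(3R)-3-(propan-2-yl)cyclopent-1-en-1-yl]oxy}zinc (not isolated) | CC(C)[Zn]OC1=C[C@@H](C(C)C)CC1 | intermediate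
4 | trimethyl{[(3R)-3-(propan-2-yl)cyclopent-1-en-1-yl]oxy}silane | C[Si](C)(C)OC1=C[C@@H](C(C)C)CC1 | intermediate
5 | (2R,3R)-3-(propan-2-yl)-2-(trimethylsilyloxy)cyclopentan-1-one (not isolated) | O=C1[C@H](O[Si](C)(C)C)[C@@H](C(C)C)CC1 | intermediate
6 | (2R,3R)-2-hydroxy-3-(propan-2-yl)cyclopentan-1-one | O=C1[C@H](O)[C@@H](C(C)C)CC1 | intermediate
7 | (triphenylphosphoranylidene)ketene | O=C=C=P(c1ccccc1)(c1ccccc1)c1ccccc1 | starting material
8 | (1R,5R)-2-oxo-5-(propan-2-yl)cyclopentyl (triphenylphosphoranylidene)acetate (not isolated) | O=C1[C@H](OC(=O)C=P(c2ccccc2)(c2ccccc2)c2ccccc2)[C@@H](C(C)C)CC1 | intermediate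
9 | (6R,6aR)-6-(propan-2-yl)-4,5,6,6a-tetrahydro-2H-cyclopenta[b]furan-2-one | O=C1C=C2CC[C@H](C(C)C)[C@H]2O1 | intermediate
10 | (6R,6aR)-6-(propan-2-yl)-4,5,6,6a-tetrahydro-2H-cyclopenta[b]furan-2-ol, both C2 epimers (not isolated) | OC1C=C2CC[C@H](C(C)C)[C@H]2O1 | intermediate
11 | (6R)-6-(propan-2-yl)-5,6-dihydro-4H-cyclopenta[b]furan | o1ccc2c1[C@@H](C(C)C)CC2 | intermediate
12 | 3-chlorobutan-2-one | CC(Cl)C(C)=O | starting material
13 | 3,3-dichlorobutan-2-one | CC(=O)C(C)(Cl)Cl | intermediate
14 | 1-chloro-1-methyl-2-oxyallyl cation (not isolated) | C=C([O-])[C+](C)Cl | intermediate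
15 | 6-chloro-6-methyl-3-(propan-2-yl)-2,3,6,7-tetrahydro-1H-3a,7-epoxyazulen-5(4H)-one; C7 ketone, C5–O–C9 bridge on the isopropyl face, C1=C10 olefin, chlorine on the bridge-oxygen face of C8 | O=C2C[C@]3(O1)[C@@H](C(C)C)CCC3=C[C@@H]1[C@@]2(C)Cl | intermediate
16 | exo-cyclopropane of 15; CH2 bridging C1 and C10 on the bridge-oxygen face | O=C2C[C@]3(O1)[C@@H](C(C)C)CC[C@@]34C[C@H]4[C@@H]1[C@@]2(C)Cl | intermediate
17 | C7 alcohol of 16; hydroxyl pointing toward the C1–C10 bridge, anti to the bridge oxygen | O[C@@H]2C[C@]3(O1)[C@@H](C(C)C)CC[C@@]34C[C@H]4[C@@H]1[C@@]2(C)Cl | intermediate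
18 | 6-chloro-6,8a-dimethyl-3-(propan-2-yl)octahydro-3a,7-epoxyazulen-5-ol; C1 methyl cis to the bridge oxygen, C10 methylene | O[C@@H]2C[C@]3(O1)[C@@H](C(C)C)CC[C@]3(C)C[C@@H]1[C@@]2(C)Cl | intermediate
19 | lithium alkoxide of 18 (not isolated) | [Li]O[C@@H]2C[C@]3(O1)[C@@H](C(C)C)CC[C@]3(C)C[C@@H]1[C@@]2(C)Cl | intermediate
20 | (3R,3aS,5R,8aR)-6,8a-dimethyl-3-(propan-2-yl)-2,3,4,5,8,8a-hexahydroazulene-3a,5(1H)-diol | O[C@@H]2C[C@]3(O)[C@@H](C(C)C)CC[C@]3(C)CC=C2C | intermediate
21 | 3,4-dimethoxybenzoyl chloride | COc1ccc(C(Cl)=O)cc1OC | starting material
22 | (3R,3aS,5R,8aR)-3a-hydroxy-6,8a-dimethyl-3-(propan-2-yl)-1,2,3,3a,4,5,8,8a-octahydroazulen-5-yl 3,4-dimethoxybenzoate | COc1ccc(C(=O)O[C@@H]2C[C@]3(O)[C@@H](C(C)C)CC[C@]3(C)CC=C2C)cc1OC | target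

## Step count and least certain steps

Total: 11 steps. Longest linear sequence: 10 steps (steps 1–4 and 6–11); step 5 is a one-step branch.

**Step 6 (key step).**
- What may go wrong: capture of cation 14 by trifluoroethoxide, or its collapse by Favorskii-type paths, before it meets the limiting furan. Substitution at C9 without ring closure is also possible, because closure onto the hindered C5 is the slow bond. Facial bias from the isopropyl group may be incomplete.
- Fallback: it sets out from 13 (with 11) and returns at 15. 13 is converted with Me3SiOTf and Et3N into the silyl enol ether (3,3-dichlorobut-1-en-2-yloxy)trimethylsilane F1. AgBF4 in CH2Cl2 at −78 °C in the presence of 11 abstracts chloride and generates the 2-(silyloxy)allyl cation with no alkoxide present. Loss of the silyl group on work-up gives 15.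

**Step 7.**
- What may go wrong: slow or face-unselective methylene transfer, because the isopropyl group lies near C1 on the reacting face. The zinc iodide formed may also ionise the allylic ether.
- Fallback: it sets out from 15 and returns at 22. The methyl is delivered after bridge opening by a temporary silicon tether.
 - 15 is reduced with LiBH(s-Bu)3 to the olefinic chloro alcohol F2.
 - n-BuLi, then lithium 4,4′-di-tert-butylbiphenylide, opens the bridge to the diene diol F3.
 - Acylation with 21 gives the C7 ester F4.
 - The tertiary hydroxyl is silylated with (bromomethyl)chlorodimethylsilane and imidazole to the bromomethylsilyl ether F5.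
 - Bu3SnH and AIBN in benzene at 80 °C give 5-exo cyclisation of the silylmethyl radical on C1, necessarily cis to the C5 oxygen; the allyl radical is reduced at C10, leading to the cyclic siloxane F6.
 - Bu4NF in DMF at 60 °C protodesilylates F6 to 22.

**Step 9.**
- What may go wrong: no reaction at the hindered cyclopropane, cleavage of the wrong ring bond, or hydrogenolysis of a cyclopropylcarbinyl C–O bond.
- Fallback: it sets out from 17 and returns at 20.
 - 17 is opened as in step 10 to the vinylcyclopropane diol F7.
 - MnO2 oxidises the allylic C7 carbinol to the cyclopropyl enone F8.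
 - Li in NH3/THF at −78 °C cleaves the C10–CH2 bond through the enone radical anion; isomerisation with DBU gives the conjugated hydroxy enone F9.
 - Me4NBH(OAc)3 in AcOH/MeCN at −20 °C (Evans–Saksena anti reduction directed by the C5 hydroxyl) gives 20.

**Step 8.**
- What may go wrong: hydride delivery from the wrong face if the axial C8 substituent obstructs the open face, or epoxide closure of the chlorohydrin alkoxide.
- Fallback: it sets out from 16 and returns at 20.
 - The C7-epimeric alcohol F10 is carried through steps 9 and 10, where C7 is a spectator, to the epimeric chloro alcohol F11 and the epimeric diol F12.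
 - MnO2 converts F12 into the hydroxy enone F9, and Me4NBH(OAc)3 reduces it to 20.
 - C7 is then set by intramolecular hydride delivery from the C5 oxygen instead of by the bridged ketone.

**Step 1.**
- What may go wrong: insufficient enantioselectivity with the branched zinc reagent, oligomerisation of the enone by the zinc enolate, or loss of the volatile enol ether.
- Fallback: it sets out from 1 and returns at 6.
 - i-PrMgCl, CuBr·SMe2 (cat.) and Me3SiCl give the racemic silyl enol ether F13.
 - mCPBA, then Et3N·3HF, gives the racemic trans hydroxy ketone F14.
 - A lipase (Burkholderia cepacia) with vinyl acetate should, by the usual empirical model for secondary alcohols, acylate the (2S,3S) enantiomer to the acetate F15 and leave 6. If the preference is the reverse, 6 is obtained from its acetate by methanolysis.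

## Further compounds

F1 | step 6 | (3,3-dichlorobut-1-en-2-yloxy)trimethylsilane | C=C(O[Si](C)(C)C)C(C)(Cl)Cl
F2 | step 7 | C7 alcohol of 15 (olefin retained; hydroxyl toward the C1=C10 bridge) | O[C@@H]2C[C@]3(O1)[C@@H](C(C)C)CCC3=C[C@@H]1[C@@]2(C)Cl
F3 | step 7 | diene diol: C5 and C7 hydroxyls, C8=C9 and C10=C1 olefins | O[C@@H]2C[C@]3(O)[C@@H](C(C)C)CCC3=CC=C2C
F4 | step 7 | C7 3,4-dimethoxybenzoate of F3 | COc1ccc(C(=O)O[C@@H]2C[C@]3(O)[C@@H](C(C)C)CCC3=CC=C2C)cc1OC
F5 | step 7 | C5 (bromomethyl)dimethylsilyl ether of F4 | COc1ccc(C(=O)O[C@@H]2C[C@]3(O[Si](C)(C)CBr)[C@@H](C(C)C)CCC3=CC=C2C)cc1OC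
F6 | step 7 | cyclic siloxane: C5–O–SiMe2–CH2–C1, cis-fused, C8=C9 olefin | COc1ccc(C(=O)O[C@@H]2C[C@]3(O[Si](C)(C)C4)[C@@H](C(C)C)CC[C@]34CC=C2C)cc1OC
F7 | step 9 | vinylcyclopropane diol: C1/C10 cyclopropane cis to the C5 hydroxyl, C8=C9 olefin | O[C@@H]2C[C@]3(O)[C@@H](C(C)C)CC[C@@]34C[C@H]4C=C2C
F8 | step 9 | cyclopropyl hydroxy enone: C7 ketone of F7 | O=C2C[C@]3(O)[C@@H](C(C)C)CC[C@@]34C[C@H]4C=C2C
F9 | step 9 | hydroxy enone: C7 ketone of 20 | O=C2C[C@]3(O)[C@@H](C(C)C)CC[C@]3(C)CC=C2C
F10 | step 8 | C7 epimer of 17 | O[C@H]2C[C@]3(O1)[C@@H](C(C)C)CC[C@@]34C[C@H]4[C@@H]1[C@@]2(C)Cl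
F11 | step 8 | C7 epimer of 18 | O[C@H]2C[C@]3(O1)[C@@H](C(C)C)CC[C@]3(C)C[C@@H]1[C@@]2(C)Cl
F12 | step 8 | C7 epimer of 20 | O[C@H]2C[C@]3(O)[C@@H](C(C)C)CC[C@]3(C)CC=C2C
F13 | step 1 | racemic trimethyl{[3-(propan-2-yl)cyclopent-1-en-1-yl]oxy}silane | C[Si](C)(C)OC1=C[C@@H](C(C)C)CC1.C[Si](C)(C)OC1=C[C@H](C(C)C)CC1
F14 | step 1 | racemic trans-2-hydroxy-3-(propan-2-yl)cyclopentan-1-one | O=C1[C@H](O)[C@@H](C(C)C)CC1.O=C1[C@@H](O)[C@H](C(C)C)CC1
F15 | step 1 | (1S,5S)-2-oxo-5-(propan-2-yl)cyclopentyl acetate | O=C1[C@@H](OC(C)=O)[C@H](C(C)C)CC1
A1 | alternative 1 | (5R,6Z,9E)-5-(tert-butyldimethylsilyloxy)-3-(methoxymethoxy)-6,9-dimethyloxacycloundeca-6,9-dien-2-one (C3 of the lactone, target C5, either epimer) | O=C1OC/C=C(\C)C/C=C(/C)[C@H](O[Si](C)(C)C(C)(C)C)CC1OCOC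
A2 | alternative 1 | cycloheptene carboxylic acid with the C5 MOM ether and the C1 methyl/vinyl centre | CC(C)(C)[Si](C)(C)O[C@@H]2C[C@](OCOC)(C(=O)O)[C@](C)(C=C)CC=C2C
A3 | alternative 2 | diazoketone: cycloheptene with C1 methine, C5 silyl ether and the C4–C3(=O)–C2 diazo side chain | C1C[C@](O[Si](C)(C)C)([C@@H](C(C)C)C(=O)C=[N+]=[N-])[C@@H](C)CC=C1C
A4 | alternative 2 | bicyclic cyclopentanone (C3 ketone) with quaternary C1 | C2C[C@]3(O[Si](C)(C)C)[C@@H](C(C)C)C(=O)C[C@]3(C)CC=C2C
A5 | alternative 3 | 2-methylene-3-methyl-3-(4-methylpent-3-enyl)-5-(prop-1-en-2-yl)tetrahydrofuran (C5 of the ring, target C9, either epimer) | C=C1OC(C(C)=C)C[C@@]1(C)CCC=C(C)C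
A6 | alternative 3 | 2,5-dimethyl-2-(4-methylpent-3-enyl)cyclohept-4-en-1-one | O=C1CCC(C)=CC[C@@]1(C)CCC=C(C)C
A7 | alternative 3 | bicyclic tertiary alcohol with C4 isopropenyl cis to hydroxyl | C2C[C@]3(O)[C@@H](C(C)=C)CC[C@]3(C)CC=C2C
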